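**Retrosynthetic overview**
- The target comes from the bis-protected flavan-4-ol 17 by removal of the 5-O-silyl and 4'-O-pivaloyl groups; rings A and B are bought as arenes and ring C is the only ring built.
- Ring C is closed at C4–C4a by an intramolecular Ni/Cr coupling of the aryl iodide and aldehyde in 15. This rests on C4 being a carbinol carbon bonded to C4a of ring A, which lies between C8a (bearing O1) and C5 (bearing oxygen), so an aryl metal at C4a reaches an aldehyde hung from O1 through C2–C3.
- Aldehyde 15 comes from the branched allyl aryl ether 12 by hydroboration–oxidation and alcohol oxidation; 12 comes from an iridium-catalysed enantioselective O-allylation of phenol 6 with cinnamyl carbonate 10, which sets C2.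
- Phenol 6 is made from 5-methoxyresorcinol by iodination between the hydroxyls, mono-silylation, O-allylation, Claisen rearrangement to the only free ortho carbon and cross-metathesis to the prenyl group; carbonate 10 comes from methyl (E)-4-hydroxycinnamate.
- The 4'-oxygen is carried as a pivalate, not a silyl ether, so that C2 is not an electron-rich, easily ionised benzylic centre during the allylic etherification and the ring closure.

Key step: step 12

Assumption: the catalyst from [Ir(cod)Cl]2 and the (Sa,Sc,Sc) antipode of 1,1'-binaphthalene-2,2'-diyl N,N-bis(1-phenylethyl)phosphoramidite (L) is taken to give the (S) branched ether, following the sense known for cinnamyl carbonates; the mirror-image ligand would be used if the sense proved opposite.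

**Route**

Step 1
Reactants: 1 5-methoxyresorcinol
Product: 2 2-iodo-5-methoxybenzene-1,3-diol
Conditions: I2 (1.05 equiv), NaHCO3, THF/H2O, 0 °C
Reagents that add atoms: iodine, II
Why: Electrophilic aromatic iodination of the resorcinol anion should take the carbon between the two hydroxyls, as resorcinol itself does under aqueous bicarbonate, and the product keeps its mirror symmetry so that only one kind of ring C–H remains.

Step 2
Reactants: 2 2-iodo-5-methoxybenzene-1,3-diol
Product: 3 2-iodo-5-methoxy-3-(triisopropylsilyloxy)phenol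
Conditions: i-Pr3SiCl (1.0 equiv), imidazole, CH2Cl2, 0 °C
Reagents that add atoms: triisopropylsilyl chloride, CC(C)[Si](Cl)(C(C)C)C(C)C
Why: Imidazole-promoted O-silylation of one of two equivalent phenols with one equivalent of a bulky chlorosilane should give the mono-ether as the main product of a statistical mixture, from which diol and bis-silyl ether can be separated and recycled.

Step 3
Reactants: 3 2-iodo-5-methoxy-3-(triisopropylsilyloxy)phenol
Product: 4 [3-(allyloxy)-2-iodo-5-methoxyphenoxy]triisopropylsilane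
Conditions: allyl bromide, K2CO3, acetone, 50 °C
Reagents that add atoms: allyl bromide, C=CCBr
Why: Williamson O-allylation of the remaining phenol is straightforward, and an aryl triisopropylsilyl ether should tolerate carbonate in acetone.

Step 4
Reactants: 4 [3-(allyloxy)-2-iodo-5-methoxyphenoxy]triisopropylsilane
Product: 5 2-allyl-6-iodo-3-methoxy-5-(triisopropylsilyloxy)phenol
Conditions: PhNEt2, 185 °C, argon
Reagents that add atoms: none
Why: In the aromatic Claisen ([3,3]-sigmatropic) rearrangement the iodine blocks one ortho carbon, so the allyl group should migrate to the free ortho carbon between the phenol oxygen and the methoxy-bearing carbon, followed by tautomerisation to the phenol.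

Step 5
Reactants: 5 2-allyl-6-iodo-3-methoxy-5-(triisopropylsilyloxy)phenol
Product: 6 6-iodo-3-methoxy-2-(3-methylbut-2-enyl)-5-(triisopropylsilyloxy)phenol
Conditions: second-generation Grubbs catalyst RuCl2(=CHPh)(H2IMes)(PCy3) (5 mol%), 2-methyl-2-butene (excess), CH2Cl2, 40 °C
Reagents that add atoms: 2-methyl-2-butene, CC=C(C)C
Why: Olefin cross-metathesis of a terminal allyl arene with excess 2-methyl-2-butene is a standard way to a prenyl arene, and the free phenol and aryl iodide are tolerated.

Step 6
Reactants: 7 methyl (E)-4-hydroxycinnamate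
Product: 8 (E)-4-hydroxycinnamyl alcohol
Conditions: i-Bu2AlH (4 equiv), toluene/THF, −78 → 0 °C; aq. KNaC4H4O6
Reagents that add atoms: none
Why: Excess aluminium hydride reduces the conjugated ester 1,2 to the allylic alcohol after the first equivalent is used up by the phenol, and the alkene geometry is kept.

Step 7
Reactants: 8 (E)-4-hydroxycinnamyl alcohol
Product: 9 4-[(E)-3-hydroxyprop-1-enyl]phenyl pivalate
Conditions: t-BuCOCl (1.05 equiv), K2CO3, acetone, 0 °C → rt
Reagents that add atoms: pivaloyl chloride, CC(C)(C)C(Cl)=O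
Why: Carbonate ionises only the phenol, so chemoselective O-acylation of the phenoxide should occur while the neutral allylic alcohol, lacking an acyl-transfer catalyst, stays free.

Step 8
Reactants: 9 4-[(E)-3-hydroxyprop-1-enyl]phenyl pivalate
Product: 10 tert-butyl (E)-3-[4-(pivaloyloxy)phenyl]allyl carbonate
Conditions: Boc2O (1.3 equiv), DMAP (10 mol%), CH2Cl2, 0 °C → rt
Reagents that add atoms: di-tert-butyl dicarbonate, CC(C)(C)OC(=O)OC(=O)OC(C)(C)C
Why: DMAP-catalysed tert-butoxycarbonylation of the primary allylic alcohol gives the allylic carbonate needed for ionisation by iridium, and its leaving group ends as bulky tert-butoxide, which should spare the aryl pivalate.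

Step 9
Reactants: 6 6-iodo-3-methoxy-2-(3-methylbut-2-enyl)-5-(triisopropylsilyloxy)phenol; 10 tert-butyl (E)-3-[4-(pivaloyloxy)phenyl]allyl carbonate (1.3 equiv)
Product: 12 4-[(S)-1-{6-iodo-3-methoxy-2-(3-methylbut-2-enyl)-5-(triisopropylsilyloxy)phenoxy}allyl]phenyl pivalate, via lithium aryloxide 11 (not isolated)
Conditions: LiN(SiMe3)2 (1.0 equiv), THF, 0 °C; then 10, [Ir(cod)Cl]2 (2 mol%), (Sa,Sc,Sc)-L (4 mol%, pre-activated with n-PrNH2), THF, rt
Reagents that add atoms: none
Why: In this iridium-catalysed asymmetric allylic etherification the cyclometalated iridium–phosphoramidite complex ionises the carbonate to an (η3-allyl) complex and the aryloxide attacks its aryl-substituted terminus from outside the metal, so the ligand sets C2 as (S), while the electron-poor 4-pivaloyloxyphenyl group should keep the branched ether from re-ionising.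

Step 10
Reactants: 12 4-[(S)-1-{6-iodo-3-methoxy-2-(3-methylbut-2-enyl)-5-(triisopropylsilyloxy)phenoxy}allyl]phenyl pivalate
Product: 14 4-[(S)-3-hydroxy-1-{6-iodo-3-methoxy-2-(3-methylbut-2-enyl)-5-(triisopropylsilyloxy)phenoxy}propyl]phenyl pivalate, via B-alkyl-9-BBN adduct 13 (not isolated)
Conditions: 9-BBN (1.5 equiv), THF, 0 °C → rt; then NaBO3·4H2O, H2O, rt
Reagents that add atoms: sodium perborate, [Na+].[Na+].O[B-]1(O)OO[B-](O)(O)OO1
Why: Anti-Markovnikov hydroboration with 9-BBN is strongly selective for the monosubstituted vinyl group over the trisubstituted prenyl alkene, and perborate oxidation is mild enough for the aryl pivalate and silyl ether; C2 is not touched.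

Step 11
Reactants: 14 4-[(S)-3-hydroxy-1-{6-iodo-3-methoxy-2-(3-methylbut-2-enyl)-5-(triisopropylsilyloxy)phenoxy}propyl]phenyl pivalate
Product: 15 4-[(S)-1-{6-iodo-3-methoxy-2-(3-methylbut-2-enyl)-5-(triisopropylsilyloxy)phenoxy}-3-oxopropyl]phenyl pivalate
Conditions: Dess–Martin periodinane (1.3 equiv), NaHCO3, CH2Cl2, 0 °C → rt; used at once
Reagents that add atoms: none
Why: Dess–Martin oxidation under bicarbonate buffer stops at the aldehyde under near-neutral conditions, which should limit loss of aryloxide from this β-aryloxy aldehyde.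

Step 12
Reactants: 15 4-[(S)-1-{6-iodo-3-methoxy-2-(3-methylbut-2-enyl)-5-(triisopropylsilyloxy)phenoxy}-3-oxopropyl]phenyl pivalate
Product: 17 4-[(2S,4R)-4-hydroxy-7-methoxy-8-(3-methylbut-2-enyl)-5-(triisopropylsilyloxy)chroman-2-yl]phenyl pivalate, via aryl–chromium dichloride 16 (not isolated)
Conditions: CrCl2 (6 equiv), NiCl2 (5 mol%), degassed DMF, rt, slow addition of 15 to 0.01 M; aq. NH4Cl
Reagents that add atoms: none
Why: CrCl2 reduces NiCl2 to zerovalent nickel, which inserts into the C4a–I bond; the aryl group passes to trivalent chromium to give 16, which adds to the tethered aldehyde carbon, forming C4–C4a and a chromium alkoxide that is freed on work-up. The closest known reaction type is the intramolecular Nozaki–Hiyama–Kishi coupling of aryl iodides with aldehydes to benzo-fused cyclic carbinols, which tolerates esters, silyl ethers and isolated alkenes. Ring C (C4a, C8a, O1, C2, C3, C4) closes in a 6-exo-trig mode, the carbonyl oxygen staying outside the ring. The new stereocentre C4 is set under substrate control by C2: in the half-chair transition state the C2 aryl group sits equatorial and the chromium-bound oxygen should take the pseudo-axial position, because the pseudo-equatorial site lies in the plane of ring A against the peri C5 triisopropylsilyloxy group; this places O4 trans to the C2 aryl, which is (4R). The step needs 2,4-trans diastereoselectivity and chemoselectivity for the C–I bond over the prenyl alkene and the aryl pivalate; the first rests on the C2 stereocentre together with the bulky peri silyl ether, the second on the mild, non-basic Ni/Cr system. High dilution and slow addition should hold back intermolecular coupling and loss of aryloxide from the aldehyde.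

Step 13
Reactants: 17 4-[(2S,4R)-4-hydroxy-7-methoxy-8-(3-methylbut-2-enyl)-5-(triisopropylsilyloxy)chroman-2-yl]phenyl pivalate
Product: 19 (2S,4R)-2-(4-hydroxyphenyl)-7-methoxy-8-(3-methylbut-2-enyl)chromane-4,5-diol, via 5-hydroxy 4'-pivalate 18 (not isolated)
Conditions: Bu4NF (2.5 equiv), THF, 0 °C; then MeOH, K2CO3, 0 °C → rt; aq. NH4Cl
Reagents that add atoms: none
Why: Fluoride cleaves the aryl O–Si bond and carbonate-mediated methanolysis (transesterification) then removes the aryl pivalate, both at or below room temperature, so neither C2 nor the C4 carbinol should be disturbed.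

**Compound list**
1 | 5-methoxyresorcinol (5-methoxybenzene-1,3-diol) | COc1cc(O)cc(O)c1 | starting material
2 | 2-iodo-5-methoxybenzene-1,3-diol | COc1cc(O)c(I)c(O)c1 | intermediate
3 | 2-iodo-5-methoxy-3-(triisopropylsilyloxy)phenol | COc1cc(O)c(I)c(O[Si](C(C)C)(C(C)C)C(C)C)c1 | intermediate
4 | [3-(allyloxy)-2-iodo-5-methoxyphenoxy]triisopropylsilane | COc1cc(OCC=C)c(I)c(O[Si](C(C)C)(C(C)C)C(C)C)c1 | intermediate
5 | 2-allyl-6-iodo-3-methoxy-5-(triisopropylsilyloxy)phenol | COc1cc(O[Si](C(C)C)(C(C)C)C(C)C)c(I)c(O)c1CC=C | intermediate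
6 | 6-iodo-3-methoxy-2-(3-methylbut-2-enyl)-5-(triisopropylsilyloxy)phenol | COc1cc(O[Si](C(C)C)(C(C)C)C(C)C)c(I)c(O)c1CC=C(C)C | intermediate
7 | methyl (E)-4-hydroxycinnamate | COC(=O)/C=C/c1ccc(O)cc1 | starting material
8 | (E)-4-hydroxycinnamyl alcohol | OC/C=C/c1ccc(O)cc1 | intermediate
9 | 4-[(E)-3-hydroxyprop-1-enyl]phenyl pivalate | OC/C=C/c1ccc(OC(=O)C(C)(C)C)cc1 | intermediate
10 | tert-butyl (E)-3-[4-(pivaloyloxy)phenyl]allyl carbonate | CC(C)(C)OC(=O)OC/C=C/c1ccc(OC(=O)C(C)(C)C)cc1 | intermediate
11 | lithium 6-iodo-3-methoxy-2-(3-methylbut-2-enyl)-5-(triisopropylsilyloxy)phenolate | [Li+].COc1cc(O[Si](C(C)C)(C(C)C)C(C)C)c(I)c([O-])c1CC=C(C)C | intermediate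
12 | 4-[(S)-1-{6-iodo-3-methoxy-2-(3-methylbut-2-enyl)-5-(triisopropylsilyloxy)phenoxy}allyl]phenyl pivalate | COc1cc(O[Si](C(C)C)(C(C)C)C(C)C)c(I)c(c1CC=C(C)C)O[C@H](c1ccc(OC(=O)C(C)(C)C)cc1)C=C | intermediate
13 | B-alkyl-9-BBN adduct of 12 (boron on the terminal carbon) | COc1cc(O[Si](C(C)C)(C(C)C)C(C)C)c(I)c(c1CC=C(C)C)O[C@H](c1ccc(OC(=O)C(C)(C)C)cc1)CCB1C2CCCC1CCC2 | intermediate
14 | 4-[(S)-3-hydroxy-1-{6-iodo-3-methoxy-2-(3-methylbut-2-enyl)-5-(triisopropylsilyloxy)phenoxy}propyl]phenyl pivalate | COc1cc(O[Si](C(C)C)(C(C)C)C(C)C)c(I)c(c1CC=C(C)C)O[C@H](c1ccc(OC(=O)C(C)(C)C)cc1)CCO | intermediate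
15 | 4-[(S)-1-{6-iodo-3-methoxy-2-(3-methylbut-2-enyl)-5-(triisopropylsilyloxy)phenoxy}-3-oxopropyl]phenyl pivalate | COc1cc(O[Si](C(C)C)(C(C)C)C(C)C)c(I)c(c1CC=C(C)C)O[C@H](c1ccc(OC(=O)C(C)(C)C)cc1)CC=O | intermediate
16 | aryl–chromium dichloride from 15 (chromium in place of iodine at C4a) | COc1cc(O[Si](C(C)C)(C(C)C)C(C)C)c([Cr](Cl)Cl)c(c1CC=C(C)C)O[C@H](c1ccc(OC(=O)C(C)(C)C)cc1)CC=O | intermediate
17 | 4-[(2S,4R)-4-hydroxy-7-methoxy-8-(3-methylbut-2-enyl)-5-(triisopropylsilyloxy)chroman-2-yl]phenyl pivalate | COc1cc(O[Si](C(C)C)(C(C)C)C(C)C)c2c(c1CC=C(C)C)O[C@H](c1ccc(OC(=O)C(C)(C)C)cc1)C[C@H]2O | intermediate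
18 | 4-[(2S,4R)-4,5-dihydroxy-7-methoxy-8-(3-methylbut-2-enyl)chroman-2-yl]phenyl pivalate | COc1cc(O)c2c(c1CC=C(C)C)O[C@H](c1ccc(OC(=O)C(C)(C)C)cc1)C[C@H]2O | intermediate
19 | (2S,4R)-2-(4-hydroxyphenyl)-7-methoxy-8-(3-methylbut-2-enyl)chromane-4,5-diol (4,5,4'-trihydroxy-7-methoxy-8-prenylflavan) | COc1cc(O)c2c(c1CC=C(C)C)O[C@H](c1ccc(O)cc1)C[C@H]2O | target

**Step count**
Total: 13 steps. Longest linear sequence: 10 steps (steps 1–5, then 9–13); the carbonate branch is 3 steps (6–8).

**Steps most likely to fail**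

1. Step 12. The addition of the aryl–chromium bond to the aldehyde may show poor facial selectivity at C4, and insertion into the hindered, electron-rich C–I bond may be slow enough for the aldehyde to lose aryloxide. The fallback sets out from 17 obtained as a mixture with its C4 epimer and sets C4 by oxidation, reduction and inversion instead. Dess–Martin oxidation should merge both epimers into 4-[(2S)-7-methoxy-8-(3-methylbut-2-enyl)-4-oxo-5-(triisopropylsilyloxy)chroman-2-yl]phenyl pivalate F1. NaBH4 in MeOH/THF at −20 °C should deliver hydride axially to give the 2,4-cis alcohol, 4-[(2S,4S)-4-hydroxy-7-methoxy-8-(3-methylbut-2-enyl)-5-(triisopropylsilyloxy)chroman-2-yl]phenyl pivalate F2. Mitsunobu inversion (PPh3, DIAD, 4-nitrobenzoic acid, toluene, 0 °C → rt) should give the (4R) ester, (2S,4R)-7-methoxy-8-(3-methylbut-2-enyl)-2-[4-(pivaloyloxy)phenyl]-5-(triisopropylsilyloxy)chroman-4-yl 4-nitrobenzoate F3. The conditions of step 13, whose methanolysis also cleaves the nitrobenzoate, bring the sequence back to the route at 19.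

2. Step 9. The doubly ortho-substituted aryloxide may attack the substituted allyl terminus slowly, so that reversible ionisation erodes the branched selectivity and the enantiomeric purity. The fallback sets out from 6 and forms the O1–C2 bond by Mitsunobu inversion of a preformed carbinol. 4-Hydroxybenzaldehyde is acylated (t-BuCOCl, Et3N) to 4-formylphenyl pivalate F4. Asymmetric allylboration with (+)-B-allyldiisopinocampheylborane (Et2O, −78 °C, ethanolamine work-up) should give 4-[(R)-1-hydroxybut-3-enyl]phenyl pivalate F5. Ozonolysis with NaBH4 work-up gives 4-[(R)-1,3-dihydroxypropyl]phenyl pivalate F6, and selective silylation of the primary hydroxyl (t-BuMe2SiCl, imidazole, 0 °C) gives 4-[(R)-3-(tert-butyldimethylsilyloxy)-1-hydroxypropyl]phenyl pivalate F7. Mitsunobu coupling of F7 with 6 (PPh3, DIAD, concentrated toluene solution, sonication) should give, with inversion, 4-[(S)-3-(tert-butyldimethylsilyloxy)-1-{6-iodo-3-methoxy-2-(3-methylbut-2-enyl)-5-(triisopropylsilyloxy)phenoxy}propyl]phenyl pivalate F8. Camphorsulfonic acid in MeOH at 0 °C removes the primary silyl ether only, and the sequence comes back to the route at 14.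

3. Step 13. Once phenoxides are present in basic methanol, the C4 carbinol, activated by the ring A oxygens and the free 5-hydroxyl, may ionise and be solvolysed, or ring C may open at C2. The fallback sets out from 17 and avoids basic methanolysis. i-Bu2AlH (CH2Cl2, −78 °C) cleaves the pivalate reductively to 4-[(2S,4R)-4-hydroxy-7-methoxy-8-(3-methylbut-2-enyl)-5-(triisopropylsilyloxy)chroman-2-yl]phenol F9. Et3N·3HF in THF at 0 °C then removes the silyl group under near-neutral conditions, and the sequence comes back to the route at 19.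

**Further compounds**
F1 | step 12 | 4-[(2S)-7-methoxy-8-(3-methylbut-2-enyl)-4-oxo-5-(triisopropylsilyloxy)chroman-2-yl]phenyl pivalate | COc1cc(O[Si](C(C)C)(C(C)C)C(C)C)c2c(c1CC=C(C)C)O[C@H](c1ccc(OC(=O)C(C)(C)C)cc1)CC2=O
F2 | step 12 | 4-[(2S,4S)-4-hydroxy-7-methoxy-8-(3-methylbut-2-enyl)-5-(triisopropylsilyloxy)chroman-2-yl]phenyl pivalate | COc1cc(O[Si](C(C)C)(C(C)C)C(C)C)c2c(c1CC=C(C)C)O[C@H](c1ccc(OC(=O)C(C)(C)C)cc1)C[C@@H]2O
F3 | step 12 | (2S,4R)-7-methoxy-8-(3-methylbut-2-enyl)-2-[4-(pivaloyloxy)phenyl]-5-(triisopropylsilyloxy)chroman-4-yl 4-nitrobenzoate | COc1cc(O[Si](C(C)C)(C(C)C)C(C)C)c2c(c1CC=C(C)C)O[C@H](c1ccc(OC(=O)C(C)(C)C)cc1)C[C@H]2OC(=O)c1ccc(cc1)[N+](=O)[O-]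
F4 | step 9 | 4-formylphenyl pivalate | CC(C)(C)C(=O)Oc1ccc(C=O)cc1
F5 | step 9 | 4-[(R)-1-hydroxybut-3-enyl]phenyl pivalate | C=CC[C@@H](O)c1ccc(OC(=O)C(C)(C)C)cc1
F6 | step 9 | 4-[(R)-1,3-dihydroxypropyl]phenyl pivalate | OCC[C@@H](O)c1ccc(OC(=O)C(C)(C)C)cc1
F7 | step 9 | 4-[(R)-3-(tert-butyldimethylsilyloxy)-1-hydroxypropyl]phenyl pivalate | CC(C)(C)[Si](C)(C)OCC[C@@H](O)c1ccc(OC(=O)C(C)(C)C)cc1
F8 | step 9 | 4-[(S)-3-(tert-butyldimethylsilyloxy)-1-{6-iodo-3-methoxy-2-(3-methylbut-2-enyl)-5-(triisopropylsilyloxy)phenoxy}propyl]phenyl pivalate | COc1cc(O[Si](C(C)C)(C(C)C)C(C)C)c(I)c(c1CC=C(C)C)O[C@H](c1ccc(OC(=O)C(C)(C)C)cc1)CCO[Si](C)(C)C(C)(C)C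
F9 | step 13 | 4-[(2S,4R)-4-hydroxy-7-methoxy-8-(3-methylbut-2-enyl)-5-(triisopropylsilyloxy)chroman-2-yl]phenol | COc1cc(O[Si](C(C)C)(C(C)C)C(C)C)c2c(c1CC=C(C)C)O[C@H](c1ccc(O)cc1)C[C@H]2O
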